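## Retrosynthetic overview
1. The target comes from an 11-OTBS, 15-ketone pentacycle by Luche reduction and desilylation. The D ring closes by 5-exo vinyl-radical cyclization (C13–C16) of a 2-bromoallyl carbinol, which is made by aldol of the C8 lactone enolate with 2-bromoacrolein (C8–C15).
2. The A ring is closed late by an intramolecular Michael addition of the γ-lactone enolate (C5) onto a C9=C10 enone. This forms the spiro quaternary C10.
3. The C9=C10 enone and the 7,20-δ-lactone (B′) come from an intramolecular aldol condensation of an α-acyloxy ketone ester.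
4. That ester joins a Birch-derived 5-carboxycyclohexenone (ring C) to a 4-methyl-4-(4,5-dihydroxypentyl)butyrolactone. The lactone is made by Cu-catalysed conjugate addition, which sets C4 and carries the 6,19-lactone.
5. Ring order: γ-lactone and ring C are pre-formed, then B′, then A, then D.

Assumptions: 4-methylfuran-2(5H)-one and 3-methoxybenzoic acid are purchasable. C8 is enolisable, so racemic C8 in acid 2 is erased later (Step 10).

---

## Route

**Step 1**
Reactants: 1 (3-methoxybenzoic acid)
Product: 2 (3-oxocyclohex-4-ene-1-carboxylic acid, racemic at C8)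
Conditions: (1) Li, NH3(l), t-BuOH, THF, –78 °C; (2) 2 M HCl, THF, 25 °C
Reagents that add atoms: water (O)
Why: Birch reduction gives the 1,4-dihydro enol ether, and acid hydrolysis with alkene conjugation gives the cyclohexenone (ring C: C11 ketone, C12=C13). C8 is racemic but is enolisable and erased in Step 10.

**Step 2**
Reactants: 3 (4-methylfuran-2(5H)-one), 4 (pent-4-en-1-ylmagnesium bromide)
Product: 5 ((4R)-4-methyl-4-(pent-4-en-1-yl)oxolan-2-one)
Conditions: 4, CuBr·SMe2 (5 mol%), Josiphos-type ligand (6 mol%), TMSCl, Et2O, –78 °C
Reagents that add atoms: none (the Grignard is reactant 4)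
Why: Cu-catalysed asymmetric conjugate addition to a β,β-disubstituted butenolide creates the quaternary C4 with the ligand-controlled (R) configuration. This is the only enantio-determining step, and all later stereocentres are substrate-controlled.

**Step 3**
Reactants: 5
Product: 6 ((4R)-4-(4,5-dihydroxypentyl)-4-methyloxolan-2-one; C10 carbinol epimers)
Conditions: OsO4 (5 mol%), NMO, acetone/H2O, 25 °C
Reagents that add atoms: N-methylmorpholine N-oxide, C[N+]1([O-])CCOCC1 (supplies the two OH oxygens)
Why: Upjohn dihydroxylation of the terminal alkene. The new carbinol stereocentre (C10) is destroyed in Step 5.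

**Step 4**
Reactants: 2, 6
Product: 7 (primary ester of 2 with diol 6; C8 and C10 epimeric mixture)
Conditions: EDC·HCl, DMAP, CH2Cl2, 0 → 25 °C
Reagents that add atoms: none
Why: Steglich esterification is selective for the unhindered primary C20–OH over the secondary C10–OH. This joins the two fragments.

**Step 5**
Reactants: 7
Product: 8 (α-acyloxy ketone)
Conditions: DMP, NaHCO3, CH2Cl2, 25 °C
Reagents that add atoms: none
Why: Dess–Martin oxidation of the secondary alcohol only. It gives C10 ketone and removes the C10 stereo-issue, and the enone, ester and lactone are untouched.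

**Step 6**
Reactants: 8
Product: 9 (B′ δ-lactone fused to the cross-conjugated cyclohexadienone, C9=C10; C8 epimeric)
Conditions: (1) DBU, LiCl, MeCN, 25 °C; (2) MsCl, Et3N, CH2Cl2, 0 → 40 °C
Reagents that add atoms: none (net loss of H2O)
Why: Intramolecular aldol condensation. The α′-enolate of the cyclohexenone (C9) adds to the C10 ketone in a 6-exo closure that forms the 7,20-lactone ring, and dehydration gives the C9=C10 enone. This is the Michael acceptor for Step 7.

**Step 7**
Reactants: 9
Product: 10 (tetracyclic keto bis-lactone: 4R, 5β-H, spiro C10 with C20 α, 9β-H; C8 epimeric)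
Conditions: t-BuOK (0.3 equiv), THF, 0 → 25 °C, 0.01 M
Reagents that add atoms: none (isomerisation)
Why: Intramolecular Michael addition (6-exo) of the γ-lactone enolate (C5) to C10 of the enone closes ring A and forms the quaternary C10.
- The axial C19 at C4 blocks the α face at C10, so C20 ends up syn to C19 and C9 is equatorial.
- The cis-fused γ-lactone fixes C5.
- C9 and C8 are enolisable, so the reversible conditions deliver the thermodynamic 9β-H.

**Step 8**
Reactants: 10
Product: 11 (11α-alcohol; allylic alcohol C11–OH, C12=C13)
Conditions: NaBH4, CeCl3·7H2O, MeOH/CH2Cl2, –78 °C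
Reagents that add atoms: none
Why: Luche 1,2-reduction. Hydride adds from the β face, anti to the bulky spiro C10 on the α face, so OH ends up α, as in the target. The lactones survive at –78 °C.

**Step 9**
Reactants: 11
Product: 12 (C11 TBS ether)
Conditions: TBSOTf, 2,6-lutidine, CH2Cl2, –78 °C
Reagents that add atoms: tert-butyldimethylsilyl triflate, CC(C)(C)[Si](C)(C)OS(=O)(=O)C(F)(F)F
Why: Silylation prevents δ→γ translactonisation to C11–O and enolate quenching in Step 10. No stereocentre is changed.

**Step 10**
Reactants: 12, 13 (2-bromoacrolein)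
Product: 14 (C8 quaternary, C15 bromoallyl carbinol; C15 epimers)
Conditions: LiHMDS, THF, –78 °C; then 13, –78 °C
Reagents that add atoms: none (13 is reactant)
Why: Aldol of the B′-lactone enolate (1,2-addition to the enal, not 5-endo conjugate addition). The electrophile approaches anti to the large C10 on C9, syn to H9, so C15 is β. This sets C8, and the C15 epimer ratio is irrelevant because it is oxidised in Step 12.

**Step 11**
Reactants: 14
Product: 15 (TBS-protected pentacycle, 15-OH)
Conditions: Bu3SnH (slow addition), AIBN, PhH, 80 °C, 0.005 M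
Reagents that add atoms: none (Br replaced by H)
Why: The vinyl radical at C16 undergoes 5-exo cyclization onto C13 of the C12=C13 alkene (Stork-type radical cyclization). The tether from β-C15 forces delivery to the β face of C13, giving the bicyclo[3.2.1]octane and the exocyclic C16=C17. The C12 radical is reduced.

**Step 12**
Reactants: 15
Product: 16 (15-oxo-16-ene)
Conditions: DMP, NaHCO3, CH2Cl2, 25 °C
Reagents that add atoms: none
Why: Oxidation of the epimeric allylic alcohols to one enone removes the C15 uncertainty.

**Step 13**
Reactants: 16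
Product: 17 (C11-OTBS, 15-endo-OH)
Conditions: NaBH4, CeCl3·7H2O, MeOH, –78 °C
Reagents that add atoms: none
Why: Luche reduction. Hydride enters from the exo face (C14 side), which is less hindered than the face toward the C9–C11–C12 bridge and ring A. This puts OH endo, as in the target.

**Step 14**
Reactants: 17
Product: 18 (Guidongnin)
Conditions: HF·pyridine, THF/pyridine, 0 → 25 °C
Reagents that add atoms: none
Why: Fluoride-mediated desilylation under non-basic conditions avoids translactonisation. Both lactones, the alkene and all stereocentres are untouched.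

---

## Compound list
1 | 3-methoxybenzoic acid | COc1cccc(c1)C(=O)O | starting material
2 | 3-oxocyclohex-4-ene-1-carboxylic acid (racemic) | OC(=O)C1CC(=O)C=CC1 | intermediate
3 | 4-methylfuran-2(5H)-one | CC1=CC(=O)OC1 | starting material
4 | pent-4-en-1-ylmagnesium bromide | C=CCCC[Mg]Br | starting material
5 | (4R)-4-methyl-4-(pent-4-en-1-yl)oxolan-2-one | C=CCCC[C@@]1(C)COC(=O)C1 | intermediate
6 | (4R)-4-(4,5-dihydroxypentyl)-4-methyloxolan-2-one (C10 epimers) | OCC(O)CCC[C@@]1(C)COC(=O)C1 | intermediate
7 | hydroxy ester from 2 and 6 (C8 and C10 epimers) | O=C(C1CC(=O)C=CC1)OCC(O)CCC[C@@]1(C)COC(=O)C1 | intermediate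
8 | α-acyloxy ketone (C8 epimers) | O=C(C1CC(=O)C=CC1)OCC(=O)CCC[C@@]1(C)COC(=O)C1 | intermediate
9 | B′-lactone cross-conjugated dienone (C8 epimers) | O=C1OCC(CCC[C@@]2(C)COC(=O)C2)=C2C(=O)C=CCC12 | intermediate
10 | tetracyclic keto bis-lactone (C8 epimers) | O=C1C=CCC2C(=O)OC[C@]3(CCC[C@@]4(C)COC(=O)[C@H]43)[C@H]12 | intermediate
11 | 11α-hydroxy analogue of 10 | O[C@@H]1C=CCC2C(=O)OC[C@]3(CCC[C@@]4(C)COC(=O)[C@H]43)[C@H]12 | intermediate
12 | 11-OTBS analogue of 11 | CC(C)(C)[Si](C)(C)O[C@@H]1C=CCC2C(=O)OC[C@]3(CCC[C@@]4(C)COC(=O)[C@H]43)[C@H]12 | intermediate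
13 | 2-bromoacrolein | C=C(Br)C=O | starting material
14 | C8-(2-bromoallyl carbinol) aldol adduct (C15 epimers) | C=C(Br)C(O)[C@]12CC=C[C@@H](O[Si](C)(C)C(C)(C)C)[C@H]1[C@@]3(CCC[C@@]4(C)COC(=O)[C@H]43)COC2=O | intermediate
15 | 11-OTBS-15-hydroxy pentacycle (C15 epimers) | C=C1[C@@H]2C[C@@H](O[Si](C)(C)C(C)(C)C)[C@H]3[C@@]4(CCC[C@@]5(C)COC(=O)[C@H]54)COC(=O)[C@]3(C2)C1O | intermediate
16 | 11-OTBS-15-oxo-16-ene | C=C1[C@@H]2C[C@@H](O[Si](C)(C)C(C)(C)C)[C@H]3[C@@]4(CCC[C@@]5(C)COC(=O)[C@H]54)COC(=O)[C@]3(C2)C1=O | intermediate
17 | 11-OTBS-15-endo-hydroxy pentacycle | C=C1[C@@H]2C[C@@H](O[Si](C)(C)C(C)(C)C)[C@H]3[C@@]4(CCC[C@@]5(C)COC(=O)[C@H]54)COC(=O)[C@]3(C2)[C@@H]1O | intermediate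
18 | Guidongnin | C=C1[C@@H]2C[C@@H](O)[C@H]3[C@@]4(CCC[C@@]5(C)COC(=O)[C@H]54)COC(=O)[C@]3(C2)[C@@H]1O | target

---

## Totals
Total steps: 14. Longest linear sequence: 13 (Steps 2–14 from 3). Step 1 runs in parallel.

## Three steps most likely to fail
1. **Step 7 (Michael, ring A).** The bond joins a tertiary enolate carbon to a β,β-disubstituted enone carbon, giving contiguous hindered centres, and γ-deprotonation or oligomerisation may compete. Fallback: reverse the bond order. Do an intramolecular aldol of the γ-lactone enolate onto the C10 ketone of 8 (C5–C10, tertiary C10–OH). Convert the alcohol to an oxalate and close C9–C10 by photoredox Giese 6-endo radical cyclization onto a C8=C9 acrylate analogue of ring C.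
2. **Step 6 (aldol condensation forming B′).** The ester tether prefers the wrong conformer, C8 enolisation would give a γ-lactone, and the enone formed is tetrasubstituted. Fallback: defer lactone formation. Use the methyl ester of 2 with the free C20 alcohol, form C9–C10 by intermolecular Mukaiyama aldol and dehydration, then close the 7,20-lactone by Yamaguchi lactonisation.
3. **Step 10 (hindered aldol forming quaternary C8).** The electrophile is bulky and the lactone enolate is very hindered. Fallback: alkylate the enolate with 2,3-dibromopropene (C15H2 instead of a carbinol), then do the radical cyclization. Install C15 oxygen afterwards by SeO2 allylic oxidation and Luche reduction.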